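**Plan**

- Enabling feature: the E C8=C9 alkene inside the 19-membered lactam ring carries its methyl on C8, next to the oxygen-bearing C7. This maps onto a ring C8≡C9 alkyne flanked by a free C7 hydroxyl.
- Retrosynthetic cuts, in order: silyl ethers and the C7 carbamate; C8–CH3 and C9–H (tin-to-methyl exchange, trans-hydrostannation); C8≡C9 (alkyne metathesis, which opens the ring); the N–C1 amide; C10–C11 (allenylstannane addition); C14–C15 (anti-aldol); C7–C8 (propynyl addition); C2=C3 (Wittig).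
- Forward: one lactone-derived C5 ester 4 is used twice, once for C3–C7 and once for C11–C14 plus the carbon that becomes the C14 methyl. Acid 14 and aniline 36 are joined as the anilide, and the only macrocycle is then closed at C8–C9.
- Stereochemistry: C6 and C12 come from the (S)-lactone. C7 comes from chelation-controlled addition. C14 and C15 come from an auxiliary-controlled anti-aldol. C10 and C11 come from a matched SE2' addition of an allenylstannane whose axis derives from a transfer-hydrogenated ynone.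
- Alkene geometry: C2=C3 from an E-selective Wittig reaction; C8=C9 from trans-hydrostannation followed by methylation with retention.

Key step: step 26

Remark: ansa-chain numbering of the target is used throughout (C1 lactam carbonyl, C7 carbamate carbon, C8=C9 alkene, C15 benzylic carbinol); the (S,S)-diamine ruthenium transfer hydrogenation of pent-3-yn-2-one is assumed to follow the facial sense known for other alkynyl methyl ketones.

**Route**

Step 1
Reactants: 1 (S)-5-(hydroxymethyl)dihydrofuran-2(3H)-one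
Product: 2 (S)-5-[(trityloxy)methyl]dihydrofuran-2(3H)-one
Conditions: Ph3CCl, pyridine, CH2Cl2, rt
Reagents that add atoms: trityl chloride, ClC(c1ccccc1)(c1ccccc1)c1ccccc1
Why: Tritylation of the primary alcohol installs a base-stable ether that cannot migrate to the neighbouring oxygen in the next step.

Step 2
Reactants: 2 (S)-5-[(trityloxy)methyl]dihydrofuran-2(3H)-one
Product: 4 methyl (S)-4-methoxy-5-(trityloxy)pentanoate, via potassium hydroxy carboxylate 3 (not isolated)
Conditions: KOH (powder), DMSO, rt; then MeI, 0 °C to rt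
Reagents that add atoms: potassium hydroxide, [K+].[OH-]; iodomethane, CI
Why: Hydroxide opens the lactone and the resulting alkoxide and carboxylate are both O-methylated (Williamson etherification plus carboxylate alkylation), which fixes the methyl ether on the stereocentre without touching its configuration.

Step 3
Reactants: 4 methyl (S)-4-methoxy-5-(trityloxy)pentanoate
Product: 5 (S)-4-methoxy-5-(trityloxy)pentanal
Conditions: i-Bu2AlH, CH2Cl2, −78 °C; Rochelle-salt work-up
Reagents that add atoms: none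
Why: Partial ester reduction should stop at the aldehyde because the tetrahedral aluminate persists at −78 °C until work-up.

Step 4
Reactants: 5 (S)-4-methoxy-5-(trityloxy)pentanal; 6 ethyl 2-(triphenylphosphoranylidene)propanoate
Product: 7 ethyl (S,E)-6-methoxy-2-methyl-7-(trityloxy)hept-2-enoate
Conditions: CH2Cl2, rt to 40 °C
Reagents that add atoms: none
Why: Wittig olefination with a stabilised α-branched ylide should give the trisubstituted E enoate that becomes C1–C3.

Step 5
Reactants: 7 ethyl (S,E)-6-methoxy-2-methyl-7-(trityloxy)hept-2-enoate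
Product: 8 ethyl (S,E)-7-hydroxy-6-methoxy-2-methylhept-2-enoate
Conditions: TsOH·H2O (cat.), EtOH, rt
Reagents that add atoms: none
Why: Acid-catalysed solvolysis of the trityl ether frees the primary alcohol, and ethanol as solvent avoids ester exchange.

Step 6
Reactants: 8 ethyl (S,E)-7-hydroxy-6-methoxy-2-methylhept-2-enoate
Product: 9 ethyl (S,E)-6-methoxy-2-methyl-7-oxohept-2-enoate
Conditions: Dess–Martin periodinane, CH2Cl2, 0 °C to rt; used crude
Reagents that add atoms: none
Why: Dess–Martin oxidation gives the α-methoxy aldehyde without base, so the C6 stereocentre should not epimerise.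

Step 7
Reactants: 9 ethyl (S,E)-6-methoxy-2-methyl-7-oxohept-2-enoate; 10 1-propynylmagnesium bromide (CH3C≡CMgBr)
Product: 11 ethyl (2E,6S,7S)-7-hydroxy-6-methoxy-2-methyldec-2-en-8-ynoate
Conditions: MgBr2·OEt2, CH2Cl2, −78 °C; then CH3C≡CMgBr (THF), −78 °C
Reagents that add atoms: none
Why: Cram-chelate addition, in which magnesium bridges the aldehyde and α-methoxy oxygens and the alkynyl Grignard attacks the chelate face that carries hydrogen, should set C7 as S (6,7-syn) while the ester is left alone at −78 °C.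

Step 8
Reactants: 11 ethyl (2E,6S,7S)-7-hydroxy-6-methoxy-2-methyldec-2-en-8-ynoate
Product: 12 (2E,6S,7S)-7-hydroxy-6-methoxy-2-methyldec-2-en-8-ynoic acid
Conditions: LiOH·H2O, THF/MeOH/H2O, rt; dilute HCl
Reagents that add atoms: none
Why: Saponification of the ethyl ester should proceed without oxa-Michael addition of the C7 hydroxyl because the α-methyl enoate is a poor acceptor.

Step 9
Reactants: 12 (2E,6S,7S)-7-hydroxy-6-methoxy-2-methyldec-2-en-8-ynoic acid
Product: 14 (2E,6S,7S)-6-methoxy-2-methyl-7-(triethylsilyloxy)dec-2-en-8-ynoic acid, via bis-silyl compound 13 (not isolated)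
Conditions: Et3SiOTf, 2,6-lutidine, CH2Cl2, −78 to 0 °C; then aq NaHCO3, MeOH, rt
Reagents that add atoms: triethylsilyl triflate, CC[Si](CC)(CC)OS(=O)(=O)C(F)(F)F
Why: The silyl triflate silylates both alcohol and acid, and the far more labile silyl ester is hydrolysed selectively in the work-up.

Step 10
Reactants: 4 methyl (S)-4-methoxy-5-(trityloxy)pentanoate
Product: 15 (S)-4-methoxy-5-(trityloxy)pentanoic acid
Conditions: LiOH·H2O, THF/MeOH/H2O, rt; cold dilute HCl to pH 4
Reagents that add atoms: none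
Why: Plain saponification gives the acid, which cannot relactonise because the C4 oxygen is methylated.

Step 11
Reactants: 15 (S)-4-methoxy-5-(trityloxy)pentanoic acid; 16 (R)-4-benzyloxazolidin-2-one
Product: 18 (R)-4-benzyl-3-[(S)-4-methoxy-5-(trityloxy)pentanoyl]oxazolidin-2-one, via mixed pivalic anhydride 17 (not isolated)
Conditions: t-BuCOCl, Et3N, THF, −20 °C; then 16, LiCl, rt
Reagents that add atoms: none
Why: Mixed-anhydride N-acylation of the oxazolidinone in the presence of LiCl attaches the auxiliary without a strong base.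

Step 12
Reactants: 19 3-hydroxy-5-nitrobenzaldehyde
Product: 20 3-nitro-5-(triisopropylsilyloxy)benzaldehyde
Conditions: i-Pr3SiCl, imidazole, DMF, rt
Reagents that add atoms: triisopropylsilyl chloride, CC(C)[Si](Cl)(C(C)C)C(C)C
Why: Silylation gives a bulky aryl silyl ether that should survive the Lewis acidic, mildly acidic and reductive steps ahead and fall in the final fluoride step.

Step 13
Reactants: 18 (R)-4-benzyl-3-[(S)-4-methoxy-5-(trityloxy)pentanoyl]oxazolidin-2-one; 20 3-nitro-5-(triisopropylsilyloxy)benzaldehyde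
Product: 22 (R)-4-benzyl-3-[(2S,4S)-2-{(R)-hydroxy[3-nitro-5-(triisopropylsilyloxy)phenyl]methyl}-4-methoxy-5-(trityloxy)pentanoyl]oxazolidin-2-one, via trimethylsilyl ether 21 (not isolated)
Conditions: MgCl2 (20 mol %), Et3N, Me3SiCl, EtOAc, rt; then PPTS, MeOH, 0 °C
Reagents that add atoms: none
Why: In this MgCl2-catalysed direct anti-aldol of an N-acyl oxazolidinone the chelated Z magnesium enolate reacts through a boat-like transition state on the face away from benzyl, which should set C14 (S) and C15 (R) as the 2,3-anti pair, the imide carbonyl being the future C14 methyl carbon.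

Step 14
Reactants: 22 (the anti-aldol adduct)
Product: 23 (R)-4-benzyl-3-[(2S,4S)-2-{(R)-(tert-butyldimethylsilyloxy)[3-nitro-5-(triisopropylsilyloxy)phenyl]methyl}-4-methoxy-5-(trityloxy)pentanoyl]oxazolidin-2-one
Conditions: t-BuMe2SiOTf, 2,6-lutidine, CH2Cl2, −78 to 0 °C
Reagents that add atoms: tert-butyldimethylsilyl triflate, CC(C)(C)[Si](C)(C)OS(=O)(=O)C(F)(F)F
Why: Silylation of the hindered benzylic alcohol with the silyl triflate blocks retro-aldol cleavage and protects C15 until the end.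

Step 15
Reactants: 23 (the O-TBS imide)
Product: 24 (2R,4S)-2-{(R)-(tert-butyldimethylsilyloxy)[3-nitro-5-(triisopropylsilyloxy)phenyl]methyl}-4-methoxy-5-(trityloxy)pentan-1-ol
Conditions: LiBH4, MeOH, THF, 0 °C
Reagents that add atoms: none
Why: Reductive cleavage of the imide gives the primary alcohol and returns the auxiliary, while the nitro group and silyl ethers are inert to LiBH4 at 0 °C.

Step 16
Reactants: 24 (the primary alcohol)
Product: 27 tert-butyl({(1R,2S,4S)-4-methoxy-2-methyl-1-[3-nitro-5-(triisopropylsilyloxy)phenyl]-5-(trityloxy)pentyl}oxy)dimethylsilane, via sulfonylhydrazine 25 (not isolated), via alkyldiazene 26 (not isolated)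
Conditions: 2-nitrobenzenesulfonylhydrazide, PPh3, DEAD, THF, −30 °C to rt
Reagents that add atoms: none
Why: Mitsunobu alkylation of the sulfonylhydrazide, loss of sulfinic acid to a monoalkyl diazene and extrusion of N2 replace the primary hydroxyl by hydrogen, turning the former carbonyl carbon into the C14 methyl group under conditions that tolerate nitro and silyl groups.

Step 17
Reactants: 27 (the C14-methyl trityl ether)
Product: 28 (2S,4S,5R)-5-(tert-butyldimethylsilyloxy)-2-methoxy-4-methyl-5-[3-nitro-5-(triisopropylsilyloxy)phenyl]pentan-1-ol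
Conditions: TsOH·H2O (cat.), MeOH/CH2Cl2, 0 °C
Reagents that add atoms: none
Why: Acid-catalysed methanolysis removes the trityl ether much faster than the secondary benzylic TBS ether, whose ionisation is disfavoured by the nitroarene, or the aryl silyl ether.

Step 18
Reactants: 28 (the C11 primary alcohol)
Product: 29 (2S,4S,5R)-5-(tert-butyldimethylsilyloxy)-2-methoxy-4-methyl-5-[3-nitro-5-(triisopropylsilyloxy)phenyl]pentanal
Conditions: Dess–Martin periodinane, CH2Cl2, 0 °C to rt; used crude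
Reagents that add atoms: none
Why: Dess–Martin oxidation gives the configurationally labile α-methoxy aldehyde under non-basic conditions.

Step 19
Reactants: 30 pent-3-yn-2-one
Product: 31 (S)-pent-3-yn-2-ol
Conditions: RuCl[(S,S)-TsDPEN](p-cymene) (1 mol %), i-PrOH, rt
Reagents that add atoms: none
Why: Noyori transfer hydrogenation delivers hydride from the chiral ruthenium hydride to one face of the ynone and should give the S propargylic alcohol.

Step 20
Reactants: 31 (S)-pent-3-yn-2-ol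
Product: 32 (S)-pent-3-yn-2-yl methanesulfonate
Conditions: MsCl, Et3N, CH2Cl2, −78 °C
Reagents that add atoms: methanesulfonyl chloride, CS(Cl)(=O)=O
Why: O-Sulfonylation activates the propargylic position with retention of configuration.

Step 21
Reactants: 32 (S)-pent-3-yn-2-yl methanesulfonate
Product: 33 (aR)-tributyl(penta-2,3-dien-2-yl)stannane
Conditions: Bu3SnH, LiN(i-Pr)2, THF, 0 °C; CuBr·SMe2, −78 °C; then 32, −78 °C
Reagents that add atoms: tributyltin hydride, CCCC[SnH](CCCC)CCCC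
Why: The stannylcuprate displaces the mesylate in an anti SN2' sense, so the central chirality of the carbinol is transferred to the aR allene axis.

Step 22
Reactants: 29 (the α-methoxy aldehyde); 33 (aR)-tributyl(penta-2,3-dien-2-yl)stannane
Product: 34 (1R,2S,4S,5R,6S)-1-(tert-butyldimethylsilyloxy)-4-methoxy-2,6-dimethyl-1-[3-nitro-5-(triisopropylsilyloxy)phenyl]non-7-yn-5-ol
Conditions: BF3·OEt2, CH2Cl2, −78 °C
Reagents that add atoms: none
Why: In this Lewis acid promoted SE2' propargylation the BF3-bound aldehyde is attacked by the allene terminus anti to tin through an open transition state that favours the syn adduct, so the allene axis fixes C10 (S), the syn preference fixes C11 (R), and the Felkin–Anh preference of the non-chelated α-methoxy aldehyde (11,12-anti) points the same way.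

Step 23
Reactants: 34 (the homopropargylic alcohol)
Product: 35 (1R,2S,4S,5R,6S)-1,5-bis(tert-butyldimethylsilyloxy)-4-methoxy-2,6-dimethyl-1-[3-nitro-5-(triisopropylsilyloxy)phenyl]non-7-yne
Conditions: t-BuMe2SiOTf, 2,6-lutidine, CH2Cl2, 0 °C
Reagents that add atoms: tert-butyldimethylsilyl triflate, CC(C)(C)[Si](C)(C)OS(=O)(=O)C(F)(F)F
Why: Silyl triflate silylation protects the hindered C11 hydroxyl so that only the C7 oxygen is free at the carbamoylation stage.

Step 24
Reactants: 35 (the nitro alkyne)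
Product: 36 3-[(1R,2S,4S,5R,6S)-1,5-bis(tert-butyldimethylsilyloxy)-4-methoxy-2,6-dimethylnon-7-yn-1-yl]-5-(triisopropylsilyloxy)aniline
Conditions: Zn dust, AcOH, THF, 0 °C to rt
Reagents that add atoms: none
Why: Dissolving-metal reduction of the nitro group gives the aniline and leaves the internal alkyne and the silyl ethers untouched.

Step 25
Reactants: 14 (2E,6S,7S)-6-methoxy-2-methyl-7-(triethylsilyloxy)dec-2-en-8-ynoic acid; 36 (the aniline)
Product: 38 seco diyne anilide (amide of 36 with acid 14; C7 O-TES; C11 and C15 O-TBS; phenol O-TIPS; methyl-capped alkynes at C8 and C9), via acid chloride 37 (not isolated)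
Conditions: 1-chloro-N,N,2-trimethylprop-1-en-1-amine, CH2Cl2, 0 °C; then 36, pyridine, 0 °C to rt
Reagents that add atoms: none
Why: The α-chloroenamine turns the acid into its chloride under neutral conditions and the aniline is then N-acylated without loss of the triethylsilyl ether or isomerisation of the enoate.

Step 26
Reactants: 38 seco diyne anilide
Product: 39 19-membered cycloalkyne lactam (C8≡C9; C7 O-TES; C11 and C15 O-TBS; phenol O-TIPS)
Conditions: Mo(≡CC6H4OMe-4)(OSiPh3)3 (15 mol %), 5 Å molecular sieves, toluene (2 mM), 80 °C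
Reagents that add atoms: none
Why: The molybdenum alkylidyne adds to one methyl-capped alkyne by [2+2] cycloaddition to a metallacyclobutadiene, which cycloreverts to release 2-butyne and leave a substrate-bound alkylidyne, and the same sequence at the second alkyne forms the C8≡C9 bond. The closest known reaction type is ring-closing alkyne metathesis with molybdenum alkylidyne silanolate catalysts. The 19-membered ring is closed by macrocyclisation through this metathesis at C8–C9, with both alkyne carbons ending up in the ring. No stereocentre is formed. The step needs alkyne-over-alkene chemoselectivity and ring closure over oligomerisation: the alkylidyne does not engage the two trisubstituted alkenes, the methyl caps give volatile 2-butyne that the sieves trap, and high dilution with all hydroxyls silylated keeps the reaction intramolecular and the catalyst alive.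

Step 27
Reactants: 39 (the cycloalkyne lactam)
Product: 40 cycloalkyne lactam with free C7 hydroxyl (C11 and C15 O-TBS; phenol O-TIPS)
Conditions: PPTS, MeOH/CH2Cl2, 0 °C
Reagents that add atoms: none
Why: Mild acid methanolysis removes the triethylsilyl ether much faster than the secondary TBS ethers or the aryl TIPS ether and frees the C7 hydroxyl as directing group.

Step 28
Reactants: 40 (the C7 propargylic alcohol)
Product: 41 C8-tributylstannyl ring alkene with C7 and C10 trans across C8=C9 (free C7 hydroxyl; C11 and C15 O-TBS; phenol O-TIPS)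
Conditions: [Cp*RuCl]4 (3 mol %), Bu3SnH, CH2Cl2, rt
Reagents that add atoms: tributyltin hydride, CCCC[SnH](CCCC)CCCC
Why: In this hydroxyl-directed ruthenium-catalysed trans-hydrostannation a hydrogen bond from the C7 hydroxyl to the chloride ligand steers tin to the proximal carbon C8 while hydrogen is delivered trans to C9.

Step 29
Reactants: 41 (the alkenylstannane)
Product: 42 (8E)-8-methyl ring alkene with free C7 hydroxyl (C11 and C15 O-TBS; phenol O-TIPS)
Conditions: MeI, Pd(PPh3)4 (cat.), Cu(O2CC4H3S), [NBu4][Ph2PO2], DMF, rt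
Reagents that add atoms: iodomethane, CI
Why: Copper-assisted Stille-type coupling of the alkenylstannane with iodomethane proceeds with retention at C8 and should give the E trisubstituted alkene, the phosphinate salt scavenging tin and suppressing protodestannation.

Step 30
Reactants: 42 (the C7 allylic alcohol)
Product: 44 C7 carbamate of 42 (C11 and C15 O-TBS; phenol O-TIPS), via trichloroacetyl carbamate 43 (not isolated)
Conditions: Cl3CC(O)NCO, CH2Cl2, 0 °C; then neutral Al2O3
Reagents that add atoms: trichloroacetyl isocyanate, O=C=NC(=O)C(Cl)(Cl)Cl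
Why: The only free hydroxyl adds to the acyl isocyanate and the trichloroacetyl group is hydrolysed on alumina to leave the primary carbamate, the anilide NH being too weakly nucleophilic to compete.

Step 31
Reactants: 44 (the tris-silyl carbamate)
Product: 45 CNP0309815.1 (target)
Conditions: HF·pyridine, pyridine, THF, 0 °C to rt
Reagents that add atoms: none
Why: Fluoride-mediated desilylation removes both TBS ethers and the aryl TIPS ether in one operation and leaves the carbamate, the lactam and both alkenes untouched.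

**Compound list**

1 | (S)-5-(hydroxymethyl)dihydrofuran-2(3H)-one | O=C1CC[C@@H](CO)O1 | starting material
2 | (S)-5-[(trityloxy)methyl]dihydrofuran-2(3H)-one | O=C1CC[C@@H](COC(c2ccccc2)(c2ccccc2)c2ccccc2)O1 | intermediate
3 | potassium (S)-4-hydroxy-5-(trityloxy)pentanoate | [K+].[O-]C(=O)CC[C@H](O)COC(c1ccccc1)(c1ccccc1)c1ccccc1 | intermediate
4 | methyl (S)-4-methoxy-5-(trityloxy)pentanoate | COC(=O)CC[C@H](OC)COC(c1ccccc1)(c1ccccc1)c1ccccc1 | intermediate
5 | (S)-4-methoxy-5-(trityloxy)pentanal | O=CCC[C@H](OC)COC(c1ccccc1)(c1ccccc1)c1ccccc1 | intermediate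
6 | ethyl 2-(triphenylphosphoranylidene)propanoate | CCOC(=O)C(C)=P(c1ccccc1)(c1ccccc1)c1ccccc1 | starting material
7 | ethyl (S,E)-6-methoxy-2-methyl-7-(trityloxy)hept-2-enoate | CCOC(=O)/C(C)=C/CC[C@H](OC)COC(c1ccccc1)(c1ccccc1)c1ccccc1 | intermediate
8 | ethyl (S,E)-7-hydroxy-6-methoxy-2-methylhept-2-enoate | CCOC(=O)/C(C)=C/CC[C@H](OC)CO | intermediate
9 | ethyl (S,E)-6-methoxy-2-methyl-7-oxohept-2-enoate | CCOC(=O)/C(C)=C/CC[C@H](OC)C=O | intermediate
10 | 1-propynylmagnesium bromide | CC#C[Mg]Br | starting material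
11 | ethyl (2E,6S,7S)-7-hydroxy-6-methoxy-2-methyldec-2-en-8-ynoate | CCOC(=O)/C(C)=C/CC[C@H](OC)[C@@H](O)C#CC | intermediate
12 | (2E,6S,7S)-7-hydroxy-6-methoxy-2-methyldec-2-en-8-ynoic acid | OC(=O)/C(C)=C/CC[C@H](OC)[C@@H](O)C#CC | intermediate
13 | triethylsilyl (2E,6S,7S)-6-methoxy-2-methyl-7-(triethylsilyloxy)dec-2-en-8-ynoate | CC[Si](CC)(CC)OC(=O)/C(C)=C/CC[C@H](OC)[C@@H](O[Si](CC)(CC)CC)C#CC | intermediate
14 | (2E,6S,7S)-6-methoxy-2-methyl-7-(triethylsilyloxy)dec-2-en-8-ynoic acid | OC(=O)/C(C)=C/CC[C@H](OC)[C@@H](O[Si](CC)(CC)CC)C#CC | intermediate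
15 | (S)-4-methoxy-5-(trityloxy)pentanoic acid | OC(=O)CC[C@H](OC)COC(c1ccccc1)(c1ccccc1)c1ccccc1 | intermediate
16 | (R)-4-benzyloxazolidin-2-one | O=C1N[C@H](Cc2ccccc2)CO1 | starting material
17 | (S)-4-methoxy-5-(trityloxy)pentanoic pivalic anhydride | CC(C)(C)C(=O)OC(=O)CC[C@H](OC)COC(c1ccccc1)(c1ccccc1)c1ccccc1 | intermediate
18 | (R)-4-benzyl-3-[(S)-4-methoxy-5-(trityloxy)pentanoyl]oxazolidin-2-one | O=C(CC[C@H](OC)COC(c1ccccc1)(c1ccccc1)c1ccccc1)N1[C@H](Cc2ccccc2)COC1=O | intermediate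
19 | 3-hydroxy-5-nitrobenzaldehyde | O=Cc1cc(O)cc(c1)[N+](=O)[O-] | starting material
20 | 3-nitro-5-(triisopropylsilyloxy)benzaldehyde | O=Cc1cc(O[Si](C(C)C)(C(C)C)C(C)C)cc(c1)[N+](=O)[O-] | intermediate
21 | O-trimethylsilyl ether of aldol adduct 22 | C(c1ccccc1)(c1ccccc1)(c1ccccc1)OC[C@@H](OC)C[C@H](C(=O)N1[C@H](Cc2ccccc2)COC1=O)[C@@H](O[Si](C)(C)C)c1cc(O[Si](C(C)C)(C(C)C)C(C)C)cc(c1)[N+](=O)[O-] | intermediate
22 | (R)-4-benzyl-3-[(2S,4S)-2-{(R)-hydroxy[3-nitro-5-(triisopropylsilyloxy)phenyl]methyl}-4-methoxy-5-(trityloxy)pentanoyl]oxazolidin-2-one | C(c1ccccc1)(c1ccccc1)(c1ccccc1)OC[C@@H](OC)C[C@H](C(=O)N1[C@H](Cc2ccccc2)COC1=O)[C@@H](O)c1cc(O[Si](C(C)C)(C(C)C)C(C)C)cc(c1)[N+](=O)[O-] | intermediate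
23 | O-tert-butyldimethylsilyl ether of 22 at the benzylic oxygen | C(c1ccccc1)(c1ccccc1)(c1ccccc1)OC[C@@H](OC)C[C@H](C(=O)N1[C@H](Cc2ccccc2)COC1=O)[C@@H](O[Si](C)(C)C(C)(C)C)c1cc(O[Si](C(C)C)(C(C)C)C(C)C)cc(c1)[N+](=O)[O-] | intermediate
24 | (2R,4S)-2-{(R)-(tert-butyldimethylsilyloxy)[3-nitro-5-(triisopropylsilyloxy)phenyl]methyl}-4-methoxy-5-(trityloxy)pentan-1-ol | C(c1ccccc1)(c1ccccc1)(c1ccccc1)OC[C@@H](OC)C[C@H](CO)[C@@H](O[Si](C)(C)C(C)(C)C)c1cc(O[Si](C(C)C)(C(C)C)C(C)C)cc(c1)[N+](=O)[O-] | intermediate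
25 | N-alkyl-N-(2-nitrophenylsulfonyl)hydrazine from 24 (CH2OH replaced by CH2N(NH2)SO2Ar) | C(c1ccccc1)(c1ccccc1)(c1ccccc1)OC[C@@H](OC)C[C@H](CN(N)S(=O)(=O)c1ccccc1[N+](=O)[O-])[C@@H](O[Si](C)(C)C(C)(C)C)c1cc(O[Si](C(C)C)(C(C)C)C(C)C)cc(c1)[N+](=O)[O-] | intermediate
26 | monoalkyl diazene from 25 (CH2N=NH) | C(c1ccccc1)(c1ccccc1)(c1ccccc1)OC[C@@H](OC)C[C@H](CN=N)[C@@H](O[Si](C)(C)C(C)(C)C)c1cc(O[Si](C(C)C)(C(C)C)C(C)C)cc(c1)[N+](=O)[O-] | intermediate
27 | tert-butyl({(1R,2S,4S)-4-methoxy-2-methyl-1-[3-nitro-5-(triisopropylsilyloxy)phenyl]-5-(trityloxy)pentyl}oxy)dimethylsilane | C(c1ccccc1)(c1ccccc1)(c1ccccc1)OC[C@@H](OC)C[C@H](C)[C@@H](O[Si](C)(C)C(C)(C)C)c1cc(O[Si](C(C)C)(C(C)C)C(C)C)cc(c1)[N+](=O)[O-] | intermediate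
28 | (2S,4S,5R)-5-(tert-butyldimethylsilyloxy)-2-methoxy-4-methyl-5-[3-nitro-5-(triisopropylsilyloxy)phenyl]pentan-1-ol | OC[C@@H](OC)C[C@H](C)[C@@H](O[Si](C)(C)C(C)(C)C)c1cc(O[Si](C(C)C)(C(C)C)C(C)C)cc(c1)[N+](=O)[O-] | intermediate
29 | (2S,4S,5R)-5-(tert-butyldimethylsilyloxy)-2-methoxy-4-methyl-5-[3-nitro-5-(triisopropylsilyloxy)phenyl]pentanal | O=C[C@@H](OC)C[C@H](C)[C@@H](O[Si](C)(C)C(C)(C)C)c1cc(O[Si](C(C)C)(C(C)C)C(C)C)cc(c1)[N+](=O)[O-] | intermediate
30 | pent-3-yn-2-one | CC#CC(C)=O | starting material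
31 | (S)-pent-3-yn-2-ol | CC#C[C@H](C)O | intermediate
32 | (S)-pent-3-yn-2-yl methanesulfonate | CC#C[C@H](C)OS(C)(=O)=O | intermediate
33 | (aR)-tributyl(penta-2,3-dien-2-yl)stannane | CCCC[Sn](CCCC)(CCCC)C(C)=[C@]=C([H])C | intermediate
34 | (1R,2S,4S,5R,6S)-1-(tert-butyldimethylsilyloxy)-4-methoxy-2,6-dimethyl-1-[3-nitro-5-(triisopropylsilyloxy)phenyl]non-7-yn-5-ol | CC#C[C@H](C)[C@@H](O)[C@@H](OC)C[C@H](C)[C@@H](O[Si](C)(C)C(C)(C)C)c1cc(O[Si](C(C)C)(C(C)C)C(C)C)cc(c1)[N+](=O)[O-] | intermediate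
35 | (1R,2S,4S,5R,6S)-1,5-bis(tert-butyldimethylsilyloxy)-4-methoxy-2,6-dimethyl-1-[3-nitro-5-(triisopropylsilyloxy)phenyl]non-7-yne | CC#C[C@H](C)[C@@H](O[Si](C)(C)C(C)(C)C)[C@@H](OC)C[C@H](C)[C@@H](O[Si](C)(C)C(C)(C)C)c1cc(O[Si](C(C)C)(C(C)C)C(C)C)cc(c1)[N+](=O)[O-] | intermediate
36 | 3-[(1R,2S,4S,5R,6S)-1,5-bis(tert-butyldimethylsilyloxy)-4-methoxy-2,6-dimethylnon-7-yn-1-yl]-5-(triisopropylsilyloxy)aniline | CC#C[C@H](C)[C@@H](O[Si](C)(C)C(C)(C)C)[C@@H](OC)C[C@H](C)[C@@H](O[Si](C)(C)C(C)(C)C)c1cc(O[Si](C(C)C)(C(C)C)C(C)C)cc(c1)N | intermediate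
37 | (2E,6S,7S)-6-methoxy-2-methyl-7-(triethylsilyloxy)dec-2-en-8-ynoyl chloride | ClC(=O)/C(C)=C/CC[C@H](OC)[C@@H](O[Si](CC)(CC)CC)C#CC | intermediate
38 | seco diyne anilide (amide of 36 with 14; C7 O-TES; C11 and C15 O-TBS; phenol O-TIPS) | CC#C[C@H](C)[C@@H](O[Si](C)(C)C(C)(C)C)[C@@H](OC)C[C@H](C)[C@@H](O[Si](C)(C)C(C)(C)C)c1cc(O[Si](C(C)C)(C(C)C)C(C)C)cc(c1)NC(=O)/C(C)=C/CC[C@H](OC)[C@@H](O[Si](CC)(CC)CC)C#CC | intermediate
39 | 19-membered cycloalkyne lactam (C8≡C9; C7 O-TES; C11 and C15 O-TBS; phenol O-TIPS) | C1#C[C@H](C)[C@@H](O[Si](C)(C)C(C)(C)C)[C@@H](OC)C[C@H](C)[C@@H](O[Si](C)(C)C(C)(C)C)c2cc(O[Si](C(C)C)(C(C)C)C(C)C)cc(c2)NC(=O)/C(C)=C/CC[C@H](OC)[C@H]1O[Si](CC)(CC)CC | intermediate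
40 | cycloalkyne lactam with free C7 hydroxyl | C1#C[C@H](C)[C@@H](O[Si](C)(C)C(C)(C)C)[C@@H](OC)C[C@H](C)[C@@H](O[Si](C)(C)C(C)(C)C)c2cc(O[Si](C(C)C)(C(C)C)C(C)C)cc(c2)NC(=O)/C(C)=C/CC[C@H](OC)[C@H]1O | intermediate
41 | C8-tributylstannyl ring alkene (C7 and C10 trans; free C7 hydroxyl) | CO[C@H]1C[C@H](C)[C@@H](O[Si](C)(C)C(C)(C)C)c2cc(O[Si](C(C)C)(C(C)C)C(C)C)cc(c2)NC(=O)/C(C)=C/CC[C@H](OC)[C@@H](O)/C([Sn](CCCC)(CCCC)CCCC)=C/[C@H](C)[C@H]1O[Si](C)(C)C(C)(C)C | intermediate
42 | (8E)-8-methyl ring alkene with free C7 hydroxyl (C11 and C15 O-TBS; phenol O-TIPS) | CO[C@H]1C[C@H](C)[C@@H](O[Si](C)(C)C(C)(C)C)c2cc(O[Si](C(C)C)(C(C)C)C(C)C)cc(c2)NC(=O)/C(C)=C/CC[C@H](OC)[C@@H](O)/C(C)=C/[C@H](C)[C@H]1O[Si](C)(C)C(C)(C)C | intermediate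
43 | C7 O-(N-trichloroacetyl)carbamate of 42 | CO[C@H]1C[C@H](C)[C@@H](O[Si](C)(C)C(C)(C)C)c2cc(O[Si](C(C)C)(C(C)C)C(C)C)cc(c2)NC(=O)/C(C)=C/CC[C@H](OC)[C@@H](OC(=O)NC(=O)C(Cl)(Cl)Cl)/C(C)=C/[C@H](C)[C@H]1O[Si](C)(C)C(C)(C)C | intermediate
44 | C7 carbamate of 42 (C11 and C15 O-TBS; phenol O-TIPS) | CO[C@H]1C[C@H](C)[C@@H](O[Si](C)(C)C(C)(C)C)c2cc(O[Si](C(C)C)(C(C)C)C(C)C)cc(c2)NC(=O)/C(C)=C/CC[C@H](OC)[C@@H](OC(N)=O)/C(C)=C/[C@H](C)[C@H]1O[Si](C)(C)C(C)(C)C | intermediate
45 | CNP0309815.1 (6S,7S,10S,11R,12S,14S,15R; 2E,8E) | CO[C@H]1C[C@H](C)[C@@H](O)c2cc(O)cc(c2)NC(=O)/C(C)=C/CC[C@H](OC)[C@@H](OC(N)=O)/C(C)=C/[C@H](C)[C@H]1O | target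

**Step count and risks**

Total step count: 31. Longest linear sequence: 20 steps (1, 2, 10, 11, 13–18, 22–31) from lactone 1.

Steps most likely to fail:

Step 22. The syn preference of the open transition state may erode, or the allene may be protodestannylated by adventitious acid, giving diastereomer mixtures or returned aldehyde. The fallback replaces the stannane by an auxiliary-controlled aldol and builds the alkyne afterwards. It sets out from 29: an Evans syn aldol with (R)-4-benzyl-3-propionyloxazolidin-2-one (Bu2BOTf, i-Pr2NEt, CH2Cl2, −78 °C) should give the C10/C11 syn-aldol imide F2. Silylation (t-BuMe2SiOTf, 2,6-lutidine) gives the C11 O-TBS imide F3, and LiBH4 reduction gives the C9 primary alcohol F4. Dess–Martin oxidation gives the C9 aldehyde F5, and Ohira–Bestmann homologation (dimethyl (1-diazo-2-oxopropyl)phosphonate, K2CO3, MeOH, 0 °C) gives the terminal alkyne F6. Methylation of the acetylide (LiN(SiMe3)2, MeOTf, THF, −78 °C) returns to the route at 35.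

Step 7. Facial selectivity may be poor because the THF-solvated alkynyl Grignard reagent competes with formation of the magnesium chelate. The fallback moves from substrate control to reagent control. It sets out from the C7 epimer mixture of 11: Dess–Martin oxidation gives the ynone ethyl (S,E)-6-methoxy-2-methyl-7-oxodec-2-en-8-ynoate F1, and transfer hydrogenation with RuCl[(R,R)-TsDPEN](p-cymene) in i-PrOH should return 11 as the 7S isomer.

Step 26. Intermolecular metathesis to oligomers may outrun ring closure, or turnover may be slow at the two branched propargylic sites next to the anilide. The fallback makes the C8≡C9 bond intermolecularly and closes the ring at the amide instead. It sets out from 35 and from bis-silyl compound 13 (isolated without aqueous work-up, used in excess): alkyne cross-metathesis with the same molybdenum alkylidyne should give the open-chain C8≡C9 nitro silyl ester F7. Bicarbonate methanolysis gives the nitro acid F8, and Zn/AcOH reduction gives the amino acid F9. Macrolactamisation under high dilution (bis(2-oxo-3-oxazolidinyl)phosphinic chloride, i-Pr2NEt, toluene, 80 °C) returns to the route at 39.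

Further compounds
F1 | step 7 | ethyl (S,E)-6-methoxy-2-methyl-7-oxodec-2-en-8-ynoate | CCOC(=O)/C(C)=C/CC[C@H](OC)C(=O)C#CC
F2 | step 22 | (R)-4-benzyl-3-[(2R,3R,4S,6S,7R)-7-(tert-butyldimethylsilyloxy)-3-hydroxy-4-methoxy-2,6-dimethyl-7-[3-nitro-5-(triisopropylsilyloxy)phenyl]heptanoyl]oxazolidin-2-one | O=C(N1[C@H](Cc2ccccc2)COC1=O)[C@H](C)[C@@H](O)[C@@H](OC)C[C@H](C)[C@@H](O[Si](C)(C)C(C)(C)C)c1cc(O[Si](C(C)C)(C(C)C)C(C)C)cc(c1)[N+](=O)[O-]
F3 | step 22 | C11 O-tert-butyldimethylsilyl ether of F2 | O=C(N1[C@H](Cc2ccccc2)COC1=O)[C@H](C)[C@@H](O[Si](C)(C)C(C)(C)C)[C@@H](OC)C[C@H](C)[C@@H](O[Si](C)(C)C(C)(C)C)c1cc(O[Si](C(C)C)(C(C)C)C(C)C)cc(c1)[N+](=O)[O-]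
F4 | step 22 | (2S,3R,4S,6S,7R)-3,7-bis(tert-butyldimethylsilyloxy)-4-methoxy-2,6-dimethyl-7-[3-nitro-5-(triisopropylsilyloxy)phenyl]heptan-1-ol | OC[C@H](C)[C@@H](O[Si](C)(C)C(C)(C)C)[C@@H](OC)C[C@H](C)[C@@H](O[Si](C)(C)C(C)(C)C)c1cc(O[Si](C(C)C)(C(C)C)C(C)C)cc(c1)[N+](=O)[O-]
F5 | step 22 | (2R,3R,4S,6S,7R)-3,7-bis(tert-butyldimethylsilyloxy)-4-methoxy-2,6-dimethyl-7-[3-nitro-5-(triisopropylsilyloxy)phenyl]heptanal | O=C[C@H](C)[C@@H](O[Si](C)(C)C(C)(C)C)[C@@H](OC)C[C@H](C)[C@@H](O[Si](C)(C)C(C)(C)C)c1cc(O[Si](C(C)C)(C(C)C)C(C)C)cc(c1)[N+](=O)[O-]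
F6 | step 22 | terminal alkyne analogue of 35 (C9≡C8–H) | C#C[C@H](C)[C@@H](O[Si](C)(C)C(C)(C)C)[C@@H](OC)C[C@H](C)[C@@H](O[Si](C)(C)C(C)(C)C)c1cc(O[Si](C(C)C)(C(C)C)C(C)C)cc(c1)[N+](=O)[O-]
F7 | step 26 | open-chain C8≡C9 nitro triethylsilyl ester (cross-metathesis product of 35 and 13) | CC[Si](CC)(CC)OC(=O)/C(C)=C/CC[C@H](OC)[C@@H](O[Si](CC)(CC)CC)C#C[C@H](C)[C@@H](O[Si](C)(C)C(C)(C)C)[C@@H](OC)C[C@H](C)[C@@H](O[Si](C)(C)C(C)(C)C)c1cc(O[Si](C(C)C)(C(C)C)C(C)C)cc(c1)[N+](=O)[O-]
F8 | step 26 | open-chain C8≡C9 nitro carboxylic acid | OC(=O)/C(C)=C/CC[C@H](OC)[C@@H](O[Si](CC)(CC)CC)C#C[C@H](C)[C@@H](O[Si](C)(C)C(C)(C)C)[C@@H](OC)C[C@H](C)[C@@H](O[Si](C)(C)C(C)(C)C)c1cc(O[Si](C(C)C)(C(C)C)C(C)C)cc(c1)[N+](=O)[O-]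
F9 | step 26 | open-chain C8≡C9 amino acid (seco acid of 39) | OC(=O)/C(C)=C/CC[C@H](OC)[C@@H](O[Si](CC)(CC)CC)C#C[C@H](C)[C@@H](O[Si](C)(C)C(C)(C)C)[C@@H](OC)C[C@H](C)[C@@H](O[Si](C)(C)C(C)(C)C)c1cc(O[Si](C(C)C)(C(C)C)C(C)C)cc(c1)N
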